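The target, as a ten-membered lactone (oxecin-2-one ring: O1, C2–C10), has the C8 carbinol bonded to sp2 carbon C7 of the endocyclic E-alkene C6=C7. This allylic alcohol is the retron of an alkenylmetal–aldehyde addition, so the route rests on a Nozaki–Hiyama–Kishi macrocyclisation. In one operation it forges C7–C8, closes the ten-membered ring and sets the C8 stereocentre (Felkin–Anh control from C9), with the E-geometry carried in from an iodoalkene. The precursor is an open-chain ester of an (E)-6-iodohex-5-enoic acid with a 2-silyloxy-3-acyloxy hexanal, assembled by Ti(OiPr)4-mediated opening of a Sharpless epoxy alcohol by the acid itself. The muconate half-ester is attached last.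

Key step: step 8

Remark: ring atoms are numbered as in oxecin-2-one (O1, C2 lactone carbonyl, C3 acyloxy carbon, C6=C7 alkene, C8 and C9 carbinols, C10 propyl-bearing carbon); on this numbering the target is (3S,6E,8R,9R,10S).

Step 1
Reactants: 1 L-homopropargylglycine, (2S)-2-aminohex-5-ynoic acid
Product: 2 (2S)-2-hydroxyhex-5-ynoic acid
Conditions: NaNO2, 1 M aq. H2SO4, 0 °C to rt
Reagents that add atoms: water, O
Why: Diazotisation of an α-amino acid, in which the carboxylate displaces N2 to an α-lactone that water reopens, so that double inversion should give net retention at C2.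

Step 2
Reactants: 2 (2S)-2-hydroxyhex-5-ynoic acid
Product: 4 (2S)-2-[(triethylsilyl)oxy]hex-5-ynoic acid, via silyl ester 3 (not isolated)
Conditions: TESCl (2.3 equiv), imidazole, DMF, 0 °C to rt; then aq. NaHCO3/THF, 0 °C; pH 4 work-up
Reagents that add atoms: chlorotriethylsilane, CC[Si](Cl)(CC)CC
Why: Silylation of both OH groups followed by selective hydrolysis of the far more labile silyl ester should leave the hindered secondary TES ether, with no stereocentre touched.

Step 3
Reactants: 4 (2S)-2-[(triethylsilyl)oxy]hex-5-ynoic acid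
Product: 5 (2S,5E)-6-iodo-2-[(triethylsilyl)oxy]hex-5-enoic acid
Conditions: Cp2Zr(H)Cl (2.3 equiv), THF, 0 °C to rt; I2, 0 °C; aq. Na2S2O3, pH 4 work-up
Reagents that add atoms: iodine, II
Why: Hydrozirconation–iodinolysis with the Schwartz reagent Cp2Zr(H)Cl, in which the first equivalent is consumed by the acid as its zirconium carboxylate, the second adds syn to the terminal alkyne with Zr at the terminus, and iodinolysis with retention should give the E-iodoalkene.

Step 4
Reactants: 6 (E)-hex-2-en-1-ol
Product: 7 (2R,3R)-3-propyloxiranemethanol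
Conditions: Ti(OiPr)4 (5 mol%), D-(−)-diethyl tartrate (6 mol%), t-BuOOH, 4 Å molecular sieves, CH2Cl2, −20 °C
Reagents that add atoms: tert-butyl hydroperoxide, CC(C)(C)OO
Why: Sharpless asymmetric epoxidation, in which the catalyst formed from Ti(OiPr)4 and the D-(−)-tartrate delivers oxygen to the alkene face that gives the (2R,3R)-trans-epoxide, setting both centres by catalyst control.

Step 5
Reactants: 5 (2S,5E)-6-iodo-2-[(triethylsilyl)oxy]hex-5-enoic acid (1.0 equiv); 7 (2R,3R)-3-propyloxiranemethanol (1.3 equiv)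
Product: 8 (2R,3S)-1,2-dihydroxyhexan-3-yl (2S,5E)-6-iodo-2-[(triethylsilyl)oxy]hex-5-enoate
Conditions: Ti(OiPr)4 (1.5 equiv), CH2Cl2, rt; aq. tartaric acid work-up
Reagents that add atoms: none
Why: Ti(OiPr)4-mediated opening of a 2,3-epoxy alcohol by a carboxylic acid, in which the titanium-bound epoxy alkoxide is attacked by the carboxylate selectively at C3 with inversion, so the ester bond and the (3S) centre should form together while C2 keeps its configuration (anti diol pattern).

Step 6
Reactants: 8 (2R,3S)-1,2-dihydroxyhexan-3-yl (2S,5E)-6-iodo-2-[(triethylsilyl)oxy]hex-5-enoate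
Product: 9 (2R,3S)-1,2-bis[(triethylsilyl)oxy]hexan-3-yl (2S,5E)-6-iodo-2-[(triethylsilyl)oxy]hex-5-enoate
Conditions: TESOTf (2.4 equiv), 2,6-lutidine, CH2Cl2, −78 °C
Reagents that add atoms: triethylsilyl trifluoromethanesulfonate, CC[Si](CC)(CC)OS(=O)(=O)C(F)(F)F
Why: Silyl ether formation with a silyl triflate and a non-nucleophilic base at low temperature should be fast enough to outrun 1,2-acyl migration in the acyloxy diol.

Step 7
Reactants: 9 (2R,3S)-1,2-bis[(triethylsilyl)oxy]hexan-3-yl (2S,5E)-6-iodo-2-[(triethylsilyl)oxy]hex-5-enoate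
Product: 10 (2S,3S)-1-oxo-2-[(triethylsilyl)oxy]hexan-3-yl (2S,5E)-6-iodo-2-[(triethylsilyl)oxy]hex-5-enoate
Conditions: (COCl)2, DMSO, CH2Cl2, −78 to −30 °C; Et3N, −78 to 0 °C
Reagents that add atoms: none
Why: Swern oxidation applied directly to a primary TES ether, in which chlorodimethylsulfonium chloride desilylates only the unhindered primary silyl ether to the alkoxysulfonium salt that collapses to the aldehyde, while the two secondary TES ethers and the iodoalkene should be untouched (the descriptor at the α-carbon changes by priority only).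

Step 8
Reactants: 10 (2S,3S)-1-oxo-2-[(triethylsilyl)oxy]hexan-3-yl (2S,5E)-6-iodo-2-[(triethylsilyl)oxy]hex-5-enoate
Product: 11 (3S,6E,8R,9R,10S)-8-hydroxy-10-propyl-3,9-bis[(triethylsilyl)oxy]-3,4,5,8,9,10-hexahydro-2H-oxecin-2-one
Conditions: CrCl2 (12 equiv), NiCl2 (0.1 equiv), degassed DMSO, 0.004 M, slow addition of 10, rt; aqueous work-up
Reagents that add atoms: none
Why: CrCl2 reduces NiCl2 to zerovalent nickel, which inserts into the C–I bond of 10; transmetalation gives an (E)-alkenyl trivalent chromium species that adds to the aldehyde, and the chromium alkoxide is hydrolysed on work-up. This is the Nozaki–Hiyama–Kishi reaction in its macrocyclising form, the closest known reaction type being the closure of iodoalkenyl aldehydes to medium-ring and macrocyclic lactones. The ten-membered lactone ring closes in a 10-exo-trig mode, alkenyl carbon C7 attacking carbonyl carbon C8 whose oxygen stays outside the ring. The new C8 stereocentre is controlled by the neighbouring C9 centre: non-chelated polar Felkin–Anh addition anti to the C9–OTES bond should give the 8,9-anti (8R) alcohol, and the E-alkene geometry is carried over from the iodoalkene with retention. The step needs chemoselectivity for the aldehyde over the ester and silyl ethers, which the weakly basic organochromium reagent provides, and cyclisation over oligomerisation, which high dilution with slow addition secures.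

Step 9
Reactants: 11 (3S,6E,8R,9R,10S)-8-hydroxy-10-propyl-3,9-bis[(triethylsilyl)oxy]-3,4,5,8,9,10-hexahydro-2H-oxecin-2-one
Product: 13 (3S,6E,8R,9S,10S)-3-hydroxy-8,9-(isopropylidenedioxy)-10-propyl-3,4,5,8,9,10-hexahydro-2H-oxecin-2-one, via triol 12 (not isolated)
Conditions: PPTS (cat.), MeOH, rt; concentrate; 2,2-dimethoxypropane, acetone, PPTS (cat.), rt
Reagents that add atoms: 2,2-dimethoxypropane, COC(C)(C)OC
Why: Acid methanolysis should remove both TES ethers, after which acetal exchange ties the adjacent C8/C9 diol into a cis-fused five-membered acetonide while the isolated C3 hydroxyl cannot form a cyclic acetal and stays free (the C9 descriptor changes by priority only).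

Step 10
Reactants: 14 ethyl (2E)-4-oxobut-2-enoate; 15 tert-butyl (triphenylphosphoranylidene)acetate
Product: 16 1-tert-butyl 6-ethyl (2E,4E)-hexa-2,4-dienedioate
Conditions: CH2Cl2, rt
Reagents that add atoms: none
Why: Wittig olefination with a stabilised ylide should give the new alkene with E geometry and leave the existing E-enoate unchanged.

Step 11
Reactants: 16 1-tert-butyl 6-ethyl (2E,4E)-hexa-2,4-dienedioate
Product: 17 (2E,4E)-6-tert-butoxy-6-oxohexa-2,4-dienoic acid
Conditions: LiOH (1.0 equiv), THF/H2O, 0 °C; then 1 M HCl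
Reagents that add atoms: lithium hydroxide, [Li+].[OH-]
Why: Saponification in which hydroxide attacks the unhindered ethyl ester, the tert-butyl ester is sterically shielded, and the carboxylate formed deactivates the diene against further attack.

Step 12
Reactants: 13 (3S,6E,8R,9S,10S)-3-hydroxy-8,9-(isopropylidenedioxy)-10-propyl-3,4,5,8,9,10-hexahydro-2H-oxecin-2-one; 17 (2E,4E)-6-tert-butoxy-6-oxohexa-2,4-dienoic acid
Product: 18 tert-butyl (3S,6E,8R,9S,10S)-8,9-(isopropylidenedioxy)-2-oxo-10-propyl-3,4,5,8,9,10-hexahydro-2H-oxecin-3-yl (2E,4E)-hexa-2,4-dienedioate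
Conditions: EDC·HCl, DMAP (cat.), CH2Cl2, 0 °C to rt
Reagents that add atoms: none
Why: Steglich esterification of the only free hydroxyl (C3) under mild carbodiimide activation, which should leave the C3 configuration and the diene geometry intact.

Step 13
Reactants: 18 tert-butyl (3S,6E,8R,9S,10S)-8,9-(isopropylidenedioxy)-2-oxo-10-propyl-3,4,5,8,9,10-hexahydro-2H-oxecin-3-yl (2E,4E)-hexa-2,4-dienedioate
Product: 19 (2E,4E)-6-{[(3S,6E,8R,9R,10S)-8,9-dihydroxy-2-oxo-10-propyl-3,4,5,8,9,10-hexahydro-2H-oxecin-3-yl]oxy}-6-oxohexa-2,4-dienoic acid (target)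
Conditions: TFA/CH2Cl2/H2O (4:4:1), 0 °C to rt
Reagents that add atoms: none
Why: Acidolysis should cleave the tert-butyl ester (loss of isobutene) and hydrolyse the acetonide in one operation, the lactone and the dienoate ester being stable to aqueous acid at this temperature.

Compound list
1 | L-homopropargylglycine, (2S)-2-aminohex-5-ynoic acid | N[C@@H](CCC#C)C(=O)O | starting material
2 | (2S)-2-hydroxyhex-5-ynoic acid | OC(=O)[C@@H](O)CCC#C | intermediate
3 | triethylsilyl (2S)-2-[(triethylsilyl)oxy]hex-5-ynoate | CC[Si](CC)(CC)OC(=O)[C@@H](O[Si](CC)(CC)CC)CCC#C | intermediate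
4 | (2S)-2-[(triethylsilyl)oxy]hex-5-ynoic acid | OC(=O)[C@@H](O[Si](CC)(CC)CC)CCC#C | intermediate
5 | (2S,5E)-6-iodo-2-[(triethylsilyl)oxy]hex-5-enoic acid | OC(=O)[C@@H](O[Si](CC)(CC)CC)CC/C=C/I | intermediate
6 | (E)-hex-2-en-1-ol | CCC/C=C/CO | starting material
7 | (2R,3R)-3-propyloxiranemethanol | CCC[C@H]1O[C@@H]1CO | intermediate
8 | (2R,3S)-1,2-dihydroxyhexan-3-yl (2S,5E)-6-iodo-2-[(triethylsilyl)oxy]hex-5-enoate | CCC[C@H](OC(=O)[C@@H](O[Si](CC)(CC)CC)CC/C=C/I)[C@H](O)CO | intermediate
9 | (2R,3S)-1,2-bis[(triethylsilyl)oxy]hexan-3-yl (2S,5E)-6-iodo-2-[(triethylsilyl)oxy]hex-5-enoate | CCC[C@H](OC(=O)[C@@H](O[Si](CC)(CC)CC)CC/C=C/I)[C@H](O[Si](CC)(CC)CC)CO[Si](CC)(CC)CC | intermediate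
10 | (2S,3S)-1-oxo-2-[(triethylsilyl)oxy]hexan-3-yl (2S,5E)-6-iodo-2-[(triethylsilyl)oxy]hex-5-enoate | CCC[C@H](OC(=O)[C@@H](O[Si](CC)(CC)CC)CC/C=C/I)[C@H](O[Si](CC)(CC)CC)C=O | intermediate
11 | (3S,6E,8R,9R,10S)-8-hydroxy-10-propyl-3,9-bis[(triethylsilyl)oxy]-3,4,5,8,9,10-hexahydro-2H-oxecin-2-one | CCC[C@@H]1OC(=O)[C@@H](O[Si](CC)(CC)CC)CC/C=C/[C@@H](O)[C@H]1O[Si](CC)(CC)CC | intermediate
12 | (3S,6E,8R,9R,10S)-3,8,9-trihydroxy-10-propyl-3,4,5,8,9,10-hexahydro-2H-oxecin-2-one | CCC[C@@H]1OC(=O)[C@@H](O)CC/C=C/[C@@H](O)[C@H]1O | intermediate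
13 | (3S,6E,8R,9S,10S)-3-hydroxy-8,9-(isopropylidenedioxy)-10-propyl-3,4,5,8,9,10-hexahydro-2H-oxecin-2-one (cis-fused acetonide) | CCC[C@@H]1OC(=O)[C@@H](O)CC/C=C/[C@H]2OC(C)(C)O[C@@H]12 | intermediate
14 | ethyl (2E)-4-oxobut-2-enoate | CCOC(=O)/C=C/C=O | starting material
15 | tert-butyl (triphenylphosphoranylidene)acetate | CC(C)(C)OC(=O)C=P(c1ccccc1)(c1ccccc1)c1ccccc1 | starting material
16 | 1-tert-butyl 6-ethyl (2E,4E)-hexa-2,4-dienedioate | CCOC(=O)/C=C/C=C/C(=O)OC(C)(C)C | intermediate
17 | (2E,4E)-6-tert-butoxy-6-oxohexa-2,4-dienoic acid | OC(=O)/C=C/C=C/C(=O)OC(C)(C)C | intermediate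
18 | tert-butyl (3S,6E,8R,9S,10S)-8,9-(isopropylidenedioxy)-2-oxo-10-propyl-3,4,5,8,9,10-hexahydro-2H-oxecin-3-yl (2E,4E)-hexa-2,4-dienedioate | CCC[C@@H]1OC(=O)[C@@H](OC(=O)/C=C/C=C/C(=O)OC(C)(C)C)CC/C=C/[C@H]2OC(C)(C)O[C@@H]12 | intermediate
19 | (2E,4E)-6-{[(3S,6E,8R,9R,10S)-8,9-dihydroxy-2-oxo-10-propyl-3,4,5,8,9,10-hexahydro-2H-oxecin-3-yl]oxy}-6-oxohexa-2,4-dienoic acid | CCC[C@@H]1OC(=O)[C@@H](OC(=O)/C=C/C=C/C(=O)O)CC/C=C/[C@@H](O)[C@H]1O | target

Total step count: 13. Longest linear sequence: 10 steps (steps 1, 2, 3, 5, 6, 7, 8, 9, 12, 13).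

Steps most likely to fail

1. Step 8. The ring-forming addition may show poor facial selectivity, because strain in the ten-membered transition state can override the Felkin–Anh preference and give a mixture of C8 epimers. The fallback sets out from 11 obtained as the epimer mixture. Dess–Martin oxidation of the allylic alcohol should give the macrocyclic enone (3S,6E,9S,10S)-10-propyl-3,9-bis[(triethylsilyl)oxy]-3,4,5,10-tetrahydro-2H-oxecine-2,8(9H)-dione F1. Reagent-controlled 1,2-reduction with (R)-2-methyl-CBS-oxazaborolidine and BH3·SMe2 (alkenyl arm as the large substituent) should then set C8 by hydride delivery and return the (8R) alcohol, coming back to the route at 11.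

2. Step 5. The α-silyloxy acid may be a sluggish nucleophile at titanium, and the ester may migrate from O3 to the neighbouring hydroxyl during opening or work-up. The fallback sets out from 7 and forms the ester bond by acylation instead. Ti(OiPr)4-mediated opening with benzoic acid should give (2R,3S)-1,2-dihydroxyhexan-3-yl benzoate F2. TESOTf/2,6-lutidine should give (2R,3S)-1,2-bis[(triethylsilyl)oxy]hexan-3-yl benzoate F3. i-Bu2AlH at −78 °C should remove the benzoate to give (2R,3S)-1,2-bis[(triethylsilyl)oxy]hexan-3-ol F4. Yamaguchi esterification of F4 with acid 5 (2,4,6-trichlorobenzoyl chloride, Et3N, DMAP) comes back to the route at 9.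

3. Step 7. Under the amine base the β-acyloxy aldehyde may lose its carboxylate by β-elimination or epimerise at the α-carbon, and desilylation may not stay confined to the primary ether. The fallback sets out from 9. Selective cleavage of the primary TES ether with HF·pyridine/pyridine in THF at 0 °C should give (2R,3S)-1-hydroxy-2-[(triethylsilyl)oxy]hexan-3-yl (2S,5E)-6-iodo-2-[(triethylsilyl)oxy]hex-5-enoate F5. Base-free oxidation with Dess–Martin periodinane (NaHCO3 buffer) comes back to the route at 10.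

Further compounds
F1 | step 8 | (3S,6E,9S,10S)-10-propyl-3,9-bis[(triethylsilyl)oxy]-3,4,5,10-tetrahydro-2H-oxecine-2,8(9H)-dione | CCC[C@@H]1OC(=O)[C@@H](O[Si](CC)(CC)CC)CC/C=C/C(=O)[C@H]1O[Si](CC)(CC)CC
F2 | step 5 | (2R,3S)-1,2-dihydroxyhexan-3-yl benzoate | CCC[C@H](OC(=O)c1ccccc1)[C@H](O)CO
F3 | step 5 | (2R,3S)-1,2-bis[(triethylsilyl)oxy]hexan-3-yl benzoate | CCC[C@H](OC(=O)c1ccccc1)[C@H](O[Si](CC)(CC)CC)CO[Si](CC)(CC)CC
F4 | step 5 | (2R,3S)-1,2-bis[(triethylsilyl)oxy]hexan-3-ol | CCC[C@H](O)[C@H](O[Si](CC)(CC)CC)CO[Si](CC)(CC)CC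
F5 | step 7 | (2R,3S)-1-hydroxy-2-[(triethylsilyl)oxy]hexan-3-yl (2S,5E)-6-iodo-2-[(triethylsilyl)oxy]hex-5-enoate | CCC[C@H](OC(=O)[C@@H](O[Si](CC)(CC)CC)CC/C=C/I)[C@H](O[Si](CC)(CC)CC)CO
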